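The target is a 1,7-diarylheptan-3-one. Counting the chain from the syringyl-bound CH2 (C1) to the catechol-bound CH2 (C7), the C2–C3(=O)–C4 segment is an acetone whose two alpha-carbons carry unlike arms, and this is the feature exploited: the route cuts C1–C2 and C4–C5. In one flask the dianion of benzyl acetoacetate is joined first through its terminal carbon to an O-benzyl syringyl-type benzylic chloride, then through its ester-bearing carbon to an O,O-dibenzyl 3-(catechol)propyl iodide. The precursors are thus three simple benzyl-protected pieces; the ester that tells C4 from C2 is lost as CO2 when a final hydrogenolysis removes all four benzyl groups.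

Key step: step 7

Assumption: the target has no stereocentre and is taken as drawn. Ring A is the 4-hydroxy-3,5-dimethoxyphenyl (syringyl) ring and ring B the 3,4-dihydroxyphenyl (catechol) ring. The benzylic partner is kept as the chloride because the bromide of so electron-rich a ring would ionise too easily, and the unactivated partner is the iodide.

Step 1
Reactants: 1 syringaldehyde (4-hydroxy-3,5-dimethoxybenzaldehyde)
Product: 2 4-(benzyloxy)-3,5-dimethoxybenzaldehyde
Conditions: BnBr, K2CO3, DMF, 60 °C
Reagents that add atoms: benzyl bromide, BrCc1ccccc1
Why: Williamson ether synthesis, in which the phenoxide formed by K2CO3 displaces bromide from benzyl bromide by SN2 while the aldehyde is inert to the mild, non-nucleophilic base.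

Step 2
Reactants: 2 4-(benzyloxy)-3,5-dimethoxybenzaldehyde
Product: 3 [4-(benzyloxy)-3,5-dimethoxyphenyl]methanol
Conditions: NaBH4, MeOH/THF, 0 °C
Reagents that add atoms: none
Why: Borohydride reduction of an aryl aldehyde to the benzylic alcohol is fast at 0 °C and leaves the aryl ethers untouched.

Step 3
Reactants: 3 [4-(benzyloxy)-3,5-dimethoxyphenyl]methanol
Product: 4 2-(benzyloxy)-5-(chloromethyl)-1,3-dimethoxybenzene
Conditions: SOCl2, CH2Cl2, 0 °C to rt; strip with toluene, use without chromatography
Reagents that add atoms: thionyl chloride, O=S(Cl)Cl
Why: Deoxychlorination with thionyl chloride through the alkyl chlorosulfite is facile for an electron-rich benzylic alcohol at 0 °C, and the aryl benzyl and methyl ethers tolerate the brief contact with HCl.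

Step 4
Reactants: 5 3-(3,4-dihydroxyphenyl)propanoic acid
Product: 6 benzyl 3-[3,4-bis(benzyloxy)phenyl]propanoate
Conditions: BnBr (3.3 equiv), K2CO3, DMF, 60 °C, argon
Reagents that add atoms: benzyl bromide, BrCc1ccccc1
Why: Williamson etherification of both phenols and O-alkylation of the carboxylate take place together with excess benzyl bromide, the argon blanket guarding the catecholate against air oxidation, so one operation masks all three acidic sites.

Step 5
Reactants: 6 benzyl 3-[3,4-bis(benzyloxy)phenyl]propanoate
Product: 7 3-[3,4-bis(benzyloxy)phenyl]propan-1-ol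
Conditions: LiAlH4, THF, 0 °C to rt; Fieser work-up
Reagents that add atoms: none
Why: Hydride reduction of the ester with LiAlH4 gives the primary alcohol, aryl benzyl ethers being inert to the reagent, and the benzyl alcohol co-product is removed by chromatography.

Step 6
Reactants: 7 3-[3,4-bis(benzyloxy)phenyl]propan-1-ol
Product: 8 1,2-bis(benzyloxy)-4-(3-iodopropyl)benzene
Conditions: PPh3, I2, imidazole, CH2Cl2, 0 °C to rt
Reagents that add atoms: iodine, [I][I]
Why: Appel-type iodination, in which the alkoxyphosphonium ion formed from the alcohol is displaced by iodide in an SN2 reaction at the unhindered primary carbon under near-neutral conditions that spare the benzyl ethers.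

Step 7
Reactants: 9 benzyl acetoacetate; 4 2-(benzyloxy)-5-(chloromethyl)-1,3-dimethoxybenzene; 8 1,2-bis(benzyloxy)-4-(3-iodopropyl)benzene
Product: 12 racemic benzyl 2-{3-[3,4-bis(benzyloxy)phenyl]propyl}-5-[4-(benzyloxy)-3,5-dimethoxyphenyl]-3-oxopentanoate, via benzyl acetoacetate sodium lithium dianion 10 (not isolated), via gamma-benzylated sodium enolate 11 (not isolated)
Conditions: 9 (1.05 equiv), NaH, THF, 0 °C; n-BuLi, 0 °C; 4 (1.0 equiv), 0 °C; then 8 (1.2 equiv), DMPU, 0 to 45 °C; aq NH4Cl
Reagents that add atoms: none
Why: NaH removes a proton from the CH2 between the two carbonyls of 9 (future C4) and n-BuLi then deprotonates the methyl group (future C2), giving dianion 10, whose terminal carbon is much more basic and nucleophilic than the delocalised internal position and therefore alone displaces chloride from benzylic chloride 4 by SN2 at 0 °C, forming C1–C2. The species left is the ordinary beta-keto ester enolate 11, which after addition of DMPU and gentle warming is C-alkylated by primary iodide 8, forming C4–C5; the closest known reaction type is the gamma-alkylation of acetoacetate dianions followed in the same flask by a classical acetoacetic ester alpha-alkylation. No ring is closed. The single new stereocentre, C4, arises racemic with no controlling element, which is harmless because decarboxylation later turns it into a CH2 group. The selectivity required is positional, each halide at its own carbon, and it is secured by the reactivity gap between the two anionic sites and by the order of addition, the reactive chloride being the limiting reagent and consumed before the iodide enters. C-alkylation is favoured over O-alkylation by the soft iodide leaving group, and a second alpha-alkylation is held back because only one equivalent of enolate is present and the monoalkylated product is more hindered and less acidic.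

Step 8
Reactants: 12 racemic benzyl 2-{3-[3,4-bis(benzyloxy)phenyl]propyl}-5-[4-(benzyloxy)-3,5-dimethoxyphenyl]-3-oxopentanoate
Product: 14 7-(3,4-dihydroxyphenyl)-1-(4-hydroxy-3,5-dimethoxyphenyl)heptan-3-one, via racemic beta-keto acid 13 (not isolated)
Conditions: H2 (1 atm), 10% Pd/C, EtOAc/EtOH, rt; filter under argon; 50 °C
Reagents that add atoms: none
Why: Hydrogenolysis over Pd/C cleaves the three aryl benzyl ethers and the benzyl ester, and the freed beta-keto acid 13 loses CO2 through the usual six-membered cyclic transition state on warming, which also erases the C4 stereocentre, while the unconjugated dialkyl ketone and the aryl methyl ethers are inert at 1 atm H2.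

Compound list
1 | syringaldehyde (4-hydroxy-3,5-dimethoxybenzaldehyde) | COc1cc(C=O)cc(OC)c1O | starting material
2 | 4-(benzyloxy)-3,5-dimethoxybenzaldehyde | COc1cc(C=O)cc(OC)c1OCc1ccccc1 | intermediate
3 | [4-(benzyloxy)-3,5-dimethoxyphenyl]methanol | COc1cc(CO)cc(OC)c1OCc1ccccc1 | intermediate
4 | 2-(benzyloxy)-5-(chloromethyl)-1,3-dimethoxybenzene | COc1cc(CCl)cc(OC)c1OCc1ccccc1 | intermediate
5 | 3-(3,4-dihydroxyphenyl)propanoic acid | O=C(O)CCc1ccc(O)c(O)c1 | starting material
6 | benzyl 3-[3,4-bis(benzyloxy)phenyl]propanoate | O=C(CCc1ccc(OCc2ccccc2)c(OCc2ccccc2)c1)OCc1ccccc1 | intermediate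
7 | 3-[3,4-bis(benzyloxy)phenyl]propan-1-ol | OCCCc1ccc(OCc2ccccc2)c(OCc2ccccc2)c1 | intermediate
8 | 1,2-bis(benzyloxy)-4-(3-iodopropyl)benzene | ICCCc1ccc(OCc2ccccc2)c(OCc2ccccc2)c1 | intermediate
9 | benzyl acetoacetate (benzyl 3-oxobutanoate) | CC(=O)CC(=O)OCc1ccccc1 | starting material
10 | sodium lithium dianion (bis-enolate) of benzyl acetoacetate | [Li+].[Na+].C=C([O-])C=C([O-])OCc1ccccc1 | intermediate
11 | sodium enolate of benzyl 5-[4-(benzyloxy)-3,5-dimethoxyphenyl]-3-oxopentanoate | [Na+].COc1cc(CCC([O-])=CC(=O)OCc2ccccc2)cc(OC)c1OCc1ccccc1 | intermediate
12 | racemic benzyl 2-{3-[3,4-bis(benzyloxy)phenyl]propyl}-5-[4-(benzyloxy)-3,5-dimethoxyphenyl]-3-oxopentanoate | COc1cc(CCC(=O)C(CCCc2ccc(OCc3ccccc3)c(OCc3ccccc3)c2)C(=O)OCc2ccccc2)cc(OC)c1OCc1ccccc1 | intermediate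
13 | racemic 2-[3-(3,4-dihydroxyphenyl)propyl]-5-(4-hydroxy-3,5-dimethoxyphenyl)-3-oxopentanoic acid | COc1cc(CCC(=O)C(CCCc2ccc(O)c(O)c2)C(=O)O)cc(OC)c1O | intermediate
14 | 7-(3,4-dihydroxyphenyl)-1-(4-hydroxy-3,5-dimethoxyphenyl)heptan-3-one | COc1cc(CCC(=O)CCCCc2ccc(O)c(O)c2)cc(OC)c1O | target

Total step count: 8
Longest linear sequence: 5 steps (steps 1, 2, 3, 7, 8 or steps 4, 5, 6, 7, 8)

Steps most likely to fail

Step 7. The stabilised enolate may react only slowly with the unactivated iodide. Then O-alkylation, a second alpha-alkylation through proton exchange, or capture of the iodide by leftover dianion would erode the doubly alkylated product. Proton transfer between dianion and monoalkylated enolate could also lead to double benzylation. Fallback: the two bond formations are separated and their order inverted. Setting out from 9 and 8, a classical acetoacetic ester alkylation (K2CO3, acetone, reflux, 9 in excess to suppress dialkylation) should give racemic benzyl 2-{3-[3,4-bis(benzyloxy)phenyl]propyl}-3-oxobutanoate F1, which is purified. Treatment with commercial LDA solution (2.1 equiv, THF, −78 to 0 °C) should give the dilithium dianion of this keto ester F2. Its terminal carbon is then benzylated with chloride 4 at 0 °C, and aqueous NH4Cl quench brings the sequence back to the route at 12.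

Step 3. The electron-rich benzylic chloride may ionise on concentration or on silica, leading to self-condensation by Friedel–Crafts alkylation or to hydrolysis. Residual HCl carried forward would also quench the dianion of step 7. Fallback: the acid-releasing chlorosulfite pathway is replaced by sulfonate activation and halide exchange under amine buffering. Setting out from 3, MsCl and Et3N in CH2Cl2 at −10 °C should give [4-(benzyloxy)-3,5-dimethoxyphenyl]methyl methanesulfonate F3, which is not isolated. Addition of LiCl in THF displaces it, and after a cold aqueous wash and drying the solution of the chloride is used directly, coming back to the route at 4.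

Step 8. Hydrogenolysis may stall through poisoning of the catalyst by traces of iodide or phosphorus residues, leaving partly benzylated material. The freed catechol may also oxidise in air during filtration. Fallback: ester removal and phenol deprotection are separated and done without hydrogen. Setting out from 12, Krapcho dealkoxycarbonylation (LiCl, wet DMSO, 140 °C) should give 7-[3,4-bis(benzyloxy)phenyl]-1-[4-(benzyloxy)-3,5-dimethoxyphenyl]heptan-3-one F4. Its three aryl benzyl ethers are then cleaved with BCl3 and pentamethylbenzene as cation scavenger in CH2Cl2 at −78 °C, conditions that spare the aryl methyl ethers, and aqueous work-up comes back to the route at 14.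

Further compounds
F1 | step 7 | racemic benzyl 2-{3-[3,4-bis(benzyloxy)phenyl]propyl}-3-oxobutanoate | CC(=O)C(CCCc1ccc(OCc2ccccc2)c(OCc2ccccc2)c1)C(=O)OCc1ccccc1
F2 | step 7 | dilithium dianion of benzyl 2-{3-[3,4-bis(benzyloxy)phenyl]propyl}-3-oxobutanoate | [Li+].[Li+].C=C([O-])C(CCCc1ccc(OCc2ccccc2)c(OCc2ccccc2)c1)=C([O-])OCc1ccccc1
F3 | step 3 | [4-(benzyloxy)-3,5-dimethoxyphenyl]methyl methanesulfonate | COc1cc(COS(C)(=O)=O)cc(OC)c1OCc1ccccc1
F4 | step 8 | 7-[3,4-bis(benzyloxy)phenyl]-1-[4-(benzyloxy)-3,5-dimethoxyphenyl]heptan-3-one | COc1cc(CCC(=O)CCCCc2ccc(OCc3ccccc3)c(OCc3ccccc3)c2)cc(OC)c1OCc1ccccc1
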